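**Retrosynthetic overview** (positions numbered as in the C18 acid: C1 = ester C=O, C9 = carbinol C, C12 = ring C=O, C13=C14 = exocyclic alkene)
1. 20 ⇒ TES ether 19 ⇒ C14–C15 Suzuki–Miyaura coupling of the (Z)-enol triflate 15 (OTf cis to C12=O fixes 13Z) with the (E)-butenylboronate 18 (fixes 15E); 15 ⇒ C13-formylation of bromoenone 12.
2. 12 ⇒ Br2/Et3N on the (R)-4-hydroxy-4-alkylcyclopentenone 9 ⇒ desilylation and allylic oxidation of 7. The C=O of 1 becomes C9–OH, and its C–OTBS becomes C12=O.
3. 7 ⇒ one-flask three-component linchpin coupling of enone 1, butane-1,4-diyl di-Grignard 5 (C5–C8) and methyl 4-bromobutanoate 4 (C1–C4). C8–C9 forms first and sets C9; C4–C5 then joins the ring half 6 to the ester half 4.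
4. Enabling feature: the unfunctionalised tetramethylene span C5–C8 between ring carbinol C9 and C4 is a butane-1,4-diyl dianion. Once one end has added to C9=O, the other C–Mg bond sits in a seven-membered chelate (O, C9, C8, C7, C6, C5, Mg) and is kept for the copper-catalysed coupling.
5. Rings: the only ring (cyclopentene C9–C13) is bought with 1 and kept throughout; no ring is formed.

Key step: step 1

Remark: (S)-1 is taken as commercially available (both enantiomers are sold); the S enantiomer is the one that leads to the target configuration at C9.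

Step 1
Reactants: 1 (4S)-4-(tert-butyldimethylsilyloxy)cyclopent-2-en-1-one; 2 1,4-dibromobutane; 3 magnesium; 4 methyl 4-bromobutanoate
Product: 7 methyl 8-[(1R,4S)-4-(tert-butyldimethylsilyloxy)-1-hydroxycyclopent-2-en-1-yl]octanoate, via di-Grignard linchpin 5 (not isolated), via alkoxide-tethered C5 Grignard 6 (not isolated)
Conditions: 2, 3, THF, 40 °C (→ 5); 1 added slowly to 5 (2 equiv), THF, −78 °C (→ 6); mixture run into 4 (excess), Li2CuCl4 (3 mol %), NMP, THF, 0 °C → rt; H2O
Reagents that add atoms: none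
Why: Proposed new method: a butane-1,4-diyl di-Grignard is spent on two different electrophiles in one flask, the closest known reaction types being the 1,2-addition of primary alkyl Grignard reagents to 4-silyloxycyclopent-2-enones and the copper-catalysed Kumada-type alkyl–alkyl coupling (Li2CuCl4, NMP) of primary alkylmagnesium halides with ω-bromo esters. Slow addition of 1 to excess 5 at −78 °C, with no copper yet present, should give clean 1,2-addition and form C8–C9; the new stereocentre C9 is controlled by the C12 OTBS group, which shields its own ring face, so that carbon enters trans to it and the carbinol oxygen ends cis (1R,4S). The step needs mono-addition, which is secured by the inverse addition and by the fact that the remaining C5–Mg bond of 6 is an alkyl(alkoxy)magnesium held in the chelate O–C9–C8–C7–C6–C5–Mg and is far less nucleophilic towards a ketone than the RMgBr ends of free 5. When the mixture is run into 4 and catalytic Li2CuCl4, C5 transmetallates from magnesium to copper and the alkylcuprate displaces the primary bromide of 4 (SN2-type oxidative addition, then reductive elimination), which forms C4–C5. The second selectivity needed, C–Br over the methyl ester, is the documented strength of this catalyst system because coupling consumes each C–Mg bond as it arrives, and surplus 5 ends as a symmetrical non-polar diester that chromatography removes. No ring is closed, the cyclopentene ring with its hindered C10=C11 bond is a spectator, and aqueous work-up frees the tertiary alcohol.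

Step 2
Reactants: 7 methyl 8-[(1R,4S)-4-(tert-butyldimethylsilyloxy)-1-hydroxycyclopent-2-en-1-yl]octanoate
Product: 8 methyl 8-[(1R,4S)-1,4-dihydroxycyclopent-2-en-1-yl]octanoate
Conditions: TBAF, AcOH, THF, rt
Reagents that add atoms: none
Why: Fluoride-mediated desilylation frees the secondary C12 alcohol, while the acetic acid buffer keeps the methyl ester and the tertiary allylic alcohol untouched and no stereocentre is affected.

Step 3
Reactants: 8 methyl 8-[(1R,4S)-1,4-dihydroxycyclopent-2-en-1-yl]octanoate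
Product: 9 methyl 8-[(1R)-1-hydroxy-4-oxocyclopent-2-en-1-yl]octanoate
Conditions: activated MnO2, CH2Cl2, rt
Reagents that add atoms: none
Why: MnO2 oxidation is selective for the secondary allylic C12–OH, the tertiary C9–OH cannot be oxidised, and the neutral conditions avoid retro-aldol opening, so C9 is kept.

Step 4
Reactants: 9 methyl 8-[(1R)-1-hydroxy-4-oxocyclopent-2-en-1-yl]octanoate
Product: 11 methyl 8-[(1R)-3-bromo-1-hydroxy-4-oxocyclopent-2-en-1-yl]octanoate, via trans-2,3-dibromo ketone 10 (not isolated)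
Conditions: Br2, CH2Cl2, 0 °C; then Et3N, 0 °C → rt
Reagents that add atoms: bromine, BrBr
Why: Bromination–dehydrobromination of an enone: anti addition of Br2 to C10=C11, then E1cB loss of HBr through the acidic C11–H, leaves bromine on the α-carbon C11, and the saturated side chain offers no competing alkene.

Step 5
Reactants: 11 methyl 8-[(1R)-3-bromo-1-hydroxy-4-oxocyclopent-2-en-1-yl]octanoate
Product: 12 methyl 8-[(1R)-3-bromo-4-oxo-1-(triethylsilyloxy)cyclopent-2-en-1-yl]octanoate
Conditions: TESOTf, 2,6-lutidine, CH2Cl2, −78 → 0 °C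
Reagents that add atoms: triethylsilyl trifluoromethanesulfonate, CC[Si](CC)(CC)OS(=O)(=O)C(F)(F)F
Why: Silyl triflate/lutidine silylation is the standard way to cap a hindered tertiary alcohol, and it blocks retro-aldol opening and alkoxide chemistry in the enolate steps that follow.

Step 6
Reactants: 12 methyl 8-[(1R)-3-bromo-4-oxo-1-(triethylsilyloxy)cyclopent-2-en-1-yl]octanoate
Product: 14 methyl 8-[(1S,5Z)-3-bromo-5-(hydroxymethylidene)-4-oxo-1-(triethylsilyloxy)cyclopent-2-en-1-yl]octanoate, via lithium dienolate 13 (not isolated)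
Conditions: LiHMDS (1.1 equiv), THF, −78 °C; HCO2CH2CF3, −78 °C; AcOH quench
Reagents that add atoms: 2,2,2-trifluoroethyl formate, O=COCC(F)(F)F
Why: Kinetic deprotonation of the ketone can only occur at C13 (C11 carries Br and the ester is far less acidic), and Claisen-type C-formylation of the dienolate with the activated formate should give the β-keto aldehyde, which rests as the hydrogen-bonded (Z)-hydroxymethylene tautomer.

Step 7
Reactants: 14 methyl 8-[(1S,5Z)-3-bromo-5-(hydroxymethylidene)-4-oxo-1-(triethylsilyloxy)cyclopent-2-en-1-yl]octanoate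
Product: 15 methyl 8-[(1S,5Z)-3-bromo-4-oxo-1-(triethylsilyloxy)-5-{[(trifluoromethanesulfonyl)oxy]methylidene}cyclopent-2-en-1-yl]octanoate
Conditions: Tf2O, LiOTf, Et3N, CH2Cl2, −78 → −20 °C
Reagents that add atoms: trifluoromethanesulfonic anhydride, O=S(=O)(OS(=O)(=O)C(F)(F)F)C(F)(F)F
Why: Chelation-controlled enol triflation of a 1,3-dicarbonyl compound: the lithium-bridged U-shaped enolate is sulfonylated on the exposed formyl oxygen, so OTf stays cis to C12=O (Z), and the E isomer would in addition press OTf against the quaternary C9.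

Step 8
Reactants: 16 but-1-yne; 17 pinacolborane
Product: 18 2-[(1E)-but-1-en-1-yl]-4,4,5,5-tetramethyl-1,3,2-dioxaborolane
Conditions: Cp2Zr(H)Cl (cat.), Et3N (cat.), neat, sealed tube, 60 °C
Reagents that add atoms: none
Why: Zirconium-catalysed syn-hydroboration of a terminal alkyne places boron on the terminal carbon and so gives the (E)-alkenylboronate.

Step 9
Reactants: 15 methyl 8-[(1S,5Z)-3-bromo-4-oxo-1-(triethylsilyloxy)-5-{[(trifluoromethanesulfonyl)oxy]methylidene}cyclopent-2-en-1-yl]octanoate; 18 2-[(1E)-but-1-en-1-yl]-4,4,5,5-tetramethyl-1,3,2-dioxaborolane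
Product: 19 methyl 8-[(1S,5Z)-3-bromo-4-oxo-5-[(2E)-pent-2-en-1-ylidene]-1-(triethylsilyloxy)cyclopent-2-en-1-yl]octanoate
Conditions: PdCl2(dppf) (cat.), K3PO4, THF/H2O, rt
Reagents that add atoms: none
Why: Suzuki–Miyaura alkenyl–alkenyl coupling runs with retention at both partners and so should give the 13Z,15E-diene, and the electron-poor β-carbon C14–OTf should add to Pd(0) faster than the α-bromoenone C11–Br, as the β-leaving group reacts first in α,β-dihalo enones and butenolides.

Step 10
Reactants: 19 methyl 8-[(1S,5Z)-3-bromo-4-oxo-5-[(2E)-pent-2-en-1-ylidene]-1-(triethylsilyloxy)cyclopent-2-en-1-yl]octanoate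
Product: 20 methyl 8-[(1S,5Z)-3-bromo-1-hydroxy-4-oxo-5-[(2E)-pent-2-en-1-ylidene]cyclopent-2-en-1-yl]octanoate (CNP0244810.1)
Conditions: HF·pyridine, THF, 0 °C
Reagents that add atoms: none
Why: Buffered HF cleaves the tertiary TES ether under non-basic conditions that should leave the cross-conjugated bromodienone, both alkene geometries, C9 and the ester intact.

**Compound list**
1 | (4S)-4-(tert-butyldimethylsilyloxy)cyclopent-2-en-1-one | O=C1C=C[C@@H](O[Si](C)(C)C(C)(C)C)C1 | starting material
2 | 1,4-dibromobutane | BrCCCCBr | starting material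
3 | magnesium | [Mg] | starting material
4 | methyl 4-bromobutanoate | COC(=O)CCCBr | starting material
5 | butane-1,4-diylbis(magnesium bromide) | Br[Mg]CCCC[Mg]Br | intermediate
6 | bromomagnesium (1R,4S)-1-[4-(bromomagnesio)butyl]-4-(tert-butyldimethylsilyloxy)cyclopent-2-en-1-olate | C1[C@H](O[Si](C)(C)C(C)(C)C)C=C[C@@]1(O[Mg]Br)CCCC[Mg]Br | intermediate
7 | methyl 8-[(1R,4S)-4-(tert-butyldimethylsilyloxy)-1-hydroxycyclopent-2-en-1-yl]octanoate | C1[C@H](O[Si](C)(C)C(C)(C)C)C=C[C@@]1(O)CCCCCCCC(=O)OC | intermediate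
8 | methyl 8-[(1R,4S)-1,4-dihydroxycyclopent-2-en-1-yl]octanoate | C1[C@H](O)C=C[C@@]1(O)CCCCCCCC(=O)OC | intermediate
9 | methyl 8-[(1R)-1-hydroxy-4-oxocyclopent-2-en-1-yl]octanoate | C1C(=O)C=C[C@@]1(O)CCCCCCCC(=O)OC | intermediate
10 | methyl 8-[(1R)-2,3-dibromo-1-hydroxy-4-oxocyclopentyl]octanoate (trans-dibromide) | C1C(=O)C(Br)C(Br)[C@@]1(O)CCCCCCCC(=O)OC | intermediate
11 | methyl 8-[(1R)-3-bromo-1-hydroxy-4-oxocyclopent-2-en-1-yl]octanoate | C1C(=O)C(Br)=C[C@@]1(O)CCCCCCCC(=O)OC | intermediate
12 | methyl 8-[(1R)-3-bromo-4-oxo-1-(triethylsilyloxy)cyclopent-2-en-1-yl]octanoate | C1C(=O)C(Br)=C[C@@]1(O[Si](CC)(CC)CC)CCCCCCCC(=O)OC | intermediate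
13 | lithium C12/C13 dienolate of 12 | C1=C(O[Li])C(Br)=C[C@@]1(O[Si](CC)(CC)CC)CCCCCCCC(=O)OC | intermediate
14 | methyl 8-[(1S,5Z)-3-bromo-5-(hydroxymethylidene)-4-oxo-1-(triethylsilyloxy)cyclopent-2-en-1-yl]octanoate | O/C=C1\C(=O)C(Br)=C[C@@]1(O[Si](CC)(CC)CC)CCCCCCCC(=O)OC | intermediate
15 | methyl 8-[(1S,5Z)-3-bromo-4-oxo-1-(triethylsilyloxy)-5-{[(trifluoromethanesulfonyl)oxy]methylidene}cyclopent-2-en-1-yl]octanoate | O=S(=O)(O/C=C1\C(=O)C(Br)=C[C@@]1(O[Si](CC)(CC)CC)CCCCCCCC(=O)OC)C(F)(F)F | intermediate
16 | but-1-yne | CCC#C | starting material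
17 | pinacolborane | CC1(C)OBOC1(C)C | starting material
18 | 2-[(1E)-but-1-en-1-yl]-4,4,5,5-tetramethyl-1,3,2-dioxaborolane | CC/C=C/B1OC(C)(C)C(C)(C)O1 | intermediate
19 | methyl 8-[(1S,5Z)-3-bromo-4-oxo-5-[(2E)-pent-2-en-1-ylidene]-1-(triethylsilyloxy)cyclopent-2-en-1-yl]octanoate | CC/C=C/C=C1\C(=O)C(Br)=C[C@@]1(O[Si](CC)(CC)CC)CCCCCCCC(=O)OC | intermediate
20 | methyl 8-[(1S,5Z)-3-bromo-1-hydroxy-4-oxo-5-[(2E)-pent-2-en-1-ylidene]cyclopent-2-en-1-yl]octanoate | CC/C=C/C=C1\C(=O)C(Br)=C[C@@]1(O)CCCCCCCC(=O)OC | target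

Total step count: 10. Longest linear sequence: 9 (steps 1–7, 9, 10; step 8 is a side branch).

**Steps most likely to fail**

1. **Step 1.**
   - What may go wrong: both C–Mg ends may add to two ketone molecules; the enone may enolise with loss of silanolate; leftover C–Mg bonds may attack the ester during the copper stage.
   - Fallback (known chemistry): it sets out from 1. Commercial but-3-en-1-ylmagnesium bromide is added (THF, −78 °C) to give (1R,4S)-1-(but-3-en-1-yl)-4-(tert-butyldimethylsilyloxy)cyclopent-2-en-1-ol F1. 9-BBN-H then hydroborates only the terminal alkene to the B-alkyl-9-borabicyclo[3.3.1]nonane derivative F2. An alkyl–alkyl Suzuki–Miyaura coupling with 4 (Pd(OAc)2, PCy3, K3PO4·H2O, THF, rt) forms the same C4–C5 bond and comes back to the route at 7.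

2. **Step 9.**
   - What may go wrong: oxidative addition may compete at C11–Br; the aqueous base may hydrolyse the enol triflate; reversible conjugate addition may erode the 13Z geometry.
   - Fallback: it sets out from 12 and comes back at 19, bypassing steps 6, 7 and 9. LiHMDS and then (E)-pent-2-enal give the aldol adduct methyl 8-[(1R)-3-bromo-5-[(2E)-1-hydroxypent-2-en-1-yl]-4-oxo-1-(triethylsilyloxy)cyclopent-2-en-1-yl]octanoate F3. MsCl/Et3N gives its mesylate F4. DBU-induced E1cB elimination gives 19 together with the (5E)-isomer of 19 F5. F5 is separated and irradiated (365 nm) to a photostationary mixture, from which more 19 is taken and the rest recycled.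

3. **Step 6.**
   - What may go wrong: proton transfer between product and dienolate may stall conversion; acylation may be slow at the hindered C13 next to quaternary C9; excess base may deprotonate the ester.
   - Fallback: it sets out from 12 and comes back at 14. Heating with tert-butoxybis(dimethylamino)methane introduces the one-carbon unit without any strong base as the enaminone methyl 8-[(1S)-3-bromo-5-[(dimethylamino)methylidene]-4-oxo-1-(triethylsilyloxy)cyclopent-2-en-1-yl]octanoate F6. Mild aqueous acid hydrolyses F6 to 14.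

**Further compounds**
F1 | step 1 | (1R,4S)-1-(but-3-en-1-yl)-4-(tert-butyldimethylsilyloxy)cyclopent-2-en-1-ol | C1[C@H](O[Si](C)(C)C(C)(C)C)C=C[C@@]1(O)CCC=C
F2 | step 1 | (1R,4S)-1-[4-(9-borabicyclo[3.3.1]nonan-9-yl)butyl]-4-(tert-butyldimethylsilyloxy)cyclopent-2-en-1-ol | C1[C@H](O[Si](C)(C)C(C)(C)C)C=C[C@@]1(O)CCCCB2C3CCCC2CCC3
F3 | step 9 | methyl 8-[(1R)-3-bromo-5-[(2E)-1-hydroxypent-2-en-1-yl]-4-oxo-1-(triethylsilyloxy)cyclopent-2-en-1-yl]octanoate | CC/C=C/C(O)C1C(=O)C(Br)=C[C@@]1(O[Si](CC)(CC)CC)CCCCCCCC(=O)OC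
F4 | step 9 | methyl 8-[(1R)-3-bromo-5-[(2E)-1-(methanesulfonyloxy)pent-2-en-1-yl]-4-oxo-1-(triethylsilyloxy)cyclopent-2-en-1-yl]octanoate | CC/C=C/C(OS(C)(=O)=O)C1C(=O)C(Br)=C[C@@]1(O[Si](CC)(CC)CC)CCCCCCCC(=O)OC
F5 | step 9 | methyl 8-[(1S,5E)-3-bromo-4-oxo-5-[(2E)-pent-2-en-1-ylidene]-1-(triethylsilyloxy)cyclopent-2-en-1-yl]octanoate | CC/C=C/C=C1/C(=O)C(Br)=C[C@@]1(O[Si](CC)(CC)CC)CCCCCCCC(=O)OC
F6 | step 6 | methyl 8-[(1S)-3-bromo-5-[(dimethylamino)methylidene]-4-oxo-1-(triethylsilyloxy)cyclopent-2-en-1-yl]octanoate | CN(C)C=C1C(=O)C(Br)=C[C@@]1(O[Si](CC)(CC)CC)CCCCCCCC(=O)OC
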